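**Retrosynthetic overview**

1. 20 ⇒ (global O-debenzylation) 19 ⇒ C4–O–C4 ether: the C4 hydroxyl of the bottom unit (alcohol 12) captures, on the β face, the C4 cation of the middle unit, released by monovalent silver from the 4β-arylthio dimer 18.
2. 18 ⇒ 4β→8 C–C bond between two monomers made from (−)-epicatechin with orthogonal C4 leaving groups (2-ethoxyethoxy in donor 16, arylthio in nucleophile 17); all rings of the top and middle units come from (−)-epicatechin.
3. 12 (2S series, not served by the natural 2R flavan-3-ols) ⇒ ring C of the bottom unit is the only ring that is built: its C2–C3 and O1–C8a bonds are made together by a domino aldol/oxa-SNAr annulation of ketone 7 with aldehyde 8. Ring A is bought as 5-fluororesorcinol and ring B as the aldehyde.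
4. Enabling feature: the C4 carbonyl of ring C in 7 and 11 (later the C4 carbinol carbon that carries the ether oxygen). It is α to C3, so C3–H can be enolised, and ortho to the C8a–F bond of ring A, so C8a accepts the aldolate oxygen O1 by addition–elimination.
5. The bottom-unit stereocenters are set after the annulation: transfer hydrogenation of racemic ketone 11, with epimerisation at C3 and selection of the 2S antipode, gives the all-cis 2S,3S,4S alcohol 12.

Key step: step 4

Remark: flavan numbering is used for every unit (O1, C2, C3, C4, C4a, C5 to C8, C8a; ring A = benzo ring, ring B = 2-aryl ring, ring C = pyran ring), the units of 20 are called top, middle and bottom, and a racemate is listed with the SMILES of the enantiomer that is carried on.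

**Route**

Step 1
Reactants: 1 5-fluorobenzene-1,3-diol
Product: 2 1,3-bis(benzyloxy)-5-fluorobenzene
Conditions: BnBr (2.2 equiv), K2CO3, DMF, 25 °C
Reagents that add atoms: benzyl bromide BrCc1ccccc1
Why: Williamson ether synthesis on both phenols, with no stereocenter involved.

Step 2
Reactants: 2 1,3-bis(benzyloxy)-5-fluorobenzene
Product: 3 1,5-bis(benzyloxy)-2-bromo-3-fluorobenzene
Conditions: NBS (1.0 equiv), MeCN, 0 °C
Reagents that add atoms: N-bromosuccinimide O=C1CCC(=O)N1Br
Why: Electrophilic aromatic bromination, which should take the position para to one benzyloxy group and ortho to the other that is flanked by F, because the alternative position between the two benzyloxy groups is more hindered.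

Step 3
Reactants: 3 1,5-bis(benzyloxy)-2-bromo-3-fluorobenzene; 4 2-(benzyloxy)-N-methoxy-N-methylacetamide
Product: 7 2-(benzyloxy)-1-[2,4-bis(benzyloxy)-6-fluorophenyl]ethan-1-one, via aryllithium 5 (not isolated), via lithium hemiaminal alkoxide 6 (not isolated)
Conditions: n-BuLi, THF, −78 °C; then 4, −78 to −30 °C; then 1 M HCl
Reagents that add atoms: none
Why: Bromine–lithium exchange followed by Weinreb ketone synthesis, in which the chelated tetrahedral adduct 6 prevents over-addition and the ortho-fluoro aryllithium 5 is kept at −78 °C so that it does not lose LiF to an aryne.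

Step 4
Reactants: 7 2-(benzyloxy)-1-[2,4-bis(benzyloxy)-6-fluorophenyl]ethan-1-one; 8 3,4-bis(benzyloxy)benzaldehyde
Product: 11 racemic trans-3,5,7-tris(benzyloxy)-2-[3,4-bis(benzyloxy)phenyl]chroman-4-one, via potassium enolate 9 (not isolated), via potassium aldolate 10 (not isolated)
Conditions: KN(SiMe3)2 (1.05 equiv), THF, −78 °C; then 8; then 18-crown-6, −78 to 25 °C (dilute); AcOH quench
Reagents that add atoms: none
Why: Proposed new method: KN(SiMe3)2 converts 7 into the chelated enolate 9, which adds through C3 to the aldehyde carbon of 8 (the C2–C3 bond), and the aldolate oxygen of 10 then displaces fluoride at C8a by addition–elimination (the O1–C8a bond), the Meisenheimer intermediate being stabilised by the ortho C4 carbonyl and inductively by the two meta benzyloxy groups. The closest known reaction types are domino aldol–SNAr annulations of activated 2-fluoroaryl carbonyl compounds and the SNAr ring closure of 1-(2-fluoroaryl)-1,3-diketone enolates to chromones; here a saturated aldolate closes a chroman-4-one instead. Ring C closes in a 6-exo mode by attack of O1 on the arene carbon C8a, and only the six-membered ring can form because the C3 oxygen is benzylated (a free 3-OH would close a benzofuranone). C3 is under thermodynamic control (retro-aldol equilibration of 10 and enolisation of the product should funnel the material to the 2,3-trans ketone with both substituents equatorial), whereas C2 is formed without absolute control and is selected by the catalyst in step 5, where C3 is re-equilibrated as well. The selectivity that is needed is chemoselectivity: cyclisation of the aldolate ahead of its dehydration to a non-cyclisable chalcone or intermolecular arylation of the enolate. It is secured by the irreversible loss of fluoride as KF, by dilution, by the single C–F bond on ring A, and by the use of one equivalent of base that ends as KF so that the product is not left in strong base.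

Step 5
Reactants: 11 racemic trans-3,5,7-tris(benzyloxy)-2-[3,4-bis(benzyloxy)phenyl]chroman-4-one
Product: 12 (2S,3S,4S)-3,5,7-tris(benzyloxy)-2-[3,4-bis(benzyloxy)phenyl]chroman-4-ol (all-cis)
Conditions: RuCl[(R,R)-TsDPEN](p-cymene) (2 mol %), HCO2H/DBU (1:1.5), CH2Cl2, 30 °C; chromatographic separation from unreacted ketone
Reagents that add atoms: none
Why: Noyori–Ikariya asymmetric transfer hydrogenation run as a resolution: the (R,R) catalyst should deliver hydride to the C4 face anti to the 2-aryl group of the 2S ketone (axial attack, matched; the descriptor is 4S because C3 carries oxygen), C3 equilibrates by enolisation under DBU so that reduction passes through the cis epimer with the C3–O bond antiperiplanar to the incoming hydride (polar Felkin–Anh, dynamic kinetic resolution at C3), and the mismatched 2R ketone is left behind and can be racemised with base through the ring-opened chalcone and resubmitted.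

Step 6
Reactants: 13 (−)-epicatechin
Product: 14 (2R,3R)-5,7-bis(benzyloxy)-2-[3,4-bis(benzyloxy)phenyl]chroman-3-ol
Conditions: BnBr (4.4 equiv), K2CO3, DMF, 25 °C
Reagents that add atoms: benzyl bromide BrCc1ccccc1
Why: Williamson benzylation of the four phenols with a carbonate base that leaves the secondary 3-OH and both stereocenters untouched.

Step 7
Reactants: 14 (2R,3R)-5,7-bis(benzyloxy)-2-[3,4-bis(benzyloxy)phenyl]chroman-3-ol
Product: 15 (2R,3R,4S)-5,7-bis(benzyloxy)-2-[3,4-bis(benzyloxy)phenyl]-4-(2-ethoxyethoxy)chroman-3-ol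
Conditions: DDQ (2 equiv), 2-ethoxyethanol (5 equiv), CH2Cl2, 25 °C
Reagents that add atoms: 2-ethoxyethanol CCOCCO
Why: Oxidative benzylic C–H etherification, in which DDQ abstracts hydride from C4 (activated by the 5,7-dialkoxy ring A) and the alcohol adds to the cation anti to the C3 oxygen and the C2 aryl group, which sets C4 as 4β (4S).

Step 8
Reactants: 15 (2R,3R,4S)-5,7-bis(benzyloxy)-2-[3,4-bis(benzyloxy)phenyl]-4-(2-ethoxyethoxy)chroman-3-ol
Product: 16 (2R,3R,4S)-3,5,7-tris(benzyloxy)-2-[3,4-bis(benzyloxy)phenyl]-4-(2-ethoxyethoxy)chromane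
Conditions: NaH, BnBr, Bu4NI (cat.), DMF, 0 to 25 °C
Reagents that add atoms: benzyl bromide BrCc1ccccc1
Why: Williamson benzylation of the secondary 3-OH, which removes the last free hydroxyl of the donor without touching any stereocenter.

Step 9
Reactants: 16 (2R,3R,4S)-3,5,7-tris(benzyloxy)-2-[3,4-bis(benzyloxy)phenyl]-4-(2-ethoxyethoxy)chromane
Product: 17 (2R,3S,4S)-3,5,7-tris(benzyloxy)-2-[3,4-bis(benzyloxy)phenyl]-4-[(2,6-dimethylphenyl)sulfanyl]chromane
Conditions: 2,6-dimethylbenzenethiol (3 equiv), BF3·OEt2 (cat.), CH2Cl2, −78 to −30 °C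
Reagents that add atoms: 2,6-dimethylbenzenethiol Cc1cccc(C)c1S
Why: Lewis-acid-mediated SN1 exchange at C4 (the thiolysis reaction of 4-substituted flavans), in which the thiol adds to the C4 cation from the β face anti to the 3-benzyloxy group, so the 4β configuration is kept (the descriptor at C3 becomes S only because sulfur outranks oxygen).

Step 10
Reactants: 16 (2R,3R,4S)-3,5,7-tris(benzyloxy)-2-[3,4-bis(benzyloxy)phenyl]-4-(2-ethoxyethoxy)chromane; 17 (2R,3S,4S)-3,5,7-tris(benzyloxy)-2-[3,4-bis(benzyloxy)phenyl]-4-[(2,6-dimethylphenyl)sulfanyl]chromane (3 equiv)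
Product: 18 deca-O-benzyl epicatechin-(4β→8)-epicatechin bearing a 4β-[(2,6-dimethylphenyl)sulfanyl] group on the lower unit
Conditions: TMSOTf (cat.), 4 Å MS, CH2Cl2, −78 °C
Reagents that add atoms: none
Why: Lewis-acid-promoted Friedel–Crafts-type interflavan coupling, in which TMSOTf should ionise only the hard 2-ethoxyethoxy leaving group of 16 while the soft and hindered arylthio group of 17 stays in place, and C8 of 17 (used in excess to suppress further chain growth) attacks the C4 cation on the β face to give the 4β→8 bond (4R).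

Step 11
Reactants: 18 deca-O-benzyl epicatechin-(4β→8)-epicatechin bearing a 4β-[(2,6-dimethylphenyl)sulfanyl] group on the lower unit; 12 (2S,3S,4S)-3,5,7-tris(benzyloxy)-2-[3,4-bis(benzyloxy)phenyl]chroman-4-ol (1.5 equiv)
Product: 19 pentadeca-O-benzyl ether of 20 (all fifteen hydroxyl groups benzylated)
Conditions: AgOTf (1.5 equiv), 2,6-di-tert-butyl-4-methylpyridine (2 equiv), 4 Å MS, CH2Cl2, −40 to 0 °C, dark
Reagents that add atoms: none
Why: Glycosylation-like SN1 etherification, in which monovalent silver abstracts the arylthio group to give the A-ring-stabilised C4 cation of the middle unit, the C4 hydroxyl of 12 captures it on the β face anti to the 3-benzyloxy and 2-aryl groups (3,4-trans, 4S), and the hindered pyridine removes the proton so that the kinetically favoured O-alkylation is not reversed into arene C-alkylation, while the configuration at C4 of 12 is untouched because only its O–H bond reacts.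

Step 12
Reactants: 19 pentadeca-O-benzyl ether of 20
Product: 20 CNP0310719.1
Conditions: H2 (1 atm), Pd(OH)2/C, THF/MeOH/H2O, 25 °C
Reagents that add atoms: none
Why: Hydrogenolysis of the fifteen benzyl ethers under neutral conditions (the standard release of oligomeric flavan-3-ols), in which the hindered secondary C4–O–C4 ether is expected to react far more slowly than the O-benzyl groups and no stereocenter is touched.

**Compound list**

1 | 5-fluorobenzene-1,3-diol | Oc1cc(O)cc(F)c1 | starting material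
2 | 1,3-bis(benzyloxy)-5-fluorobenzene | Fc1cc(OCc2ccccc2)cc(OCc2ccccc2)c1 | intermediate
3 | 1,5-bis(benzyloxy)-2-bromo-3-fluorobenzene | Brc1c(F)cc(OCc2ccccc2)cc1OCc1ccccc1 | intermediate
4 | 2-(benzyloxy)-N-methoxy-N-methylacetamide | CON(C)C(=O)COCc1ccccc1 | starting material
5 | [2,4-bis(benzyloxy)-6-fluorophenyl]lithium (aryllithium) | [Li]c1c(F)cc(OCc2ccccc2)cc1OCc1ccccc1 | intermediate
6 | lithium 2-(benzyloxy)-1-[2,4-bis(benzyloxy)-6-fluorophenyl]-1-[methoxy(methyl)amino]ethan-1-olate (lithium hemiaminal alkoxide, racemic) | [Li+].[O-]C(COCc1ccccc1)(N(C)OC)c1c(F)cc(OCc2ccccc2)cc1OCc1ccccc1 | intermediate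
7 | 2-(benzyloxy)-1-[2,4-bis(benzyloxy)-6-fluorophenyl]ethan-1-one | O=C(COCc1ccccc1)c1c(F)cc(OCc2ccccc2)cc1OCc1ccccc1 | intermediate
8 | 3,4-bis(benzyloxy)benzaldehyde | O=Cc1ccc(OCc2ccccc2)c(OCc2ccccc2)c1 | starting material
9 | potassium (Z)-2-(benzyloxy)-1-[2,4-bis(benzyloxy)-6-fluorophenyl]ethen-1-olate (potassium enolate) | [K+].[O-]/C(=C\OCc1ccccc1)c1c(F)cc(OCc2ccccc2)cc1OCc1ccccc1 | intermediate
10 | potassium 2-(benzyloxy)-3-[2,4-bis(benzyloxy)-6-fluorophenyl]-1-[3,4-bis(benzyloxy)phenyl]-3-oxopropan-1-olate (potassium aldolate, equilibrating mixture of stereoisomers) | [K+].[O-]C(c1ccc(OCc2ccccc2)c(OCc2ccccc2)c1)C(OCc1ccccc1)C(=O)c1c(F)cc(OCc2ccccc2)cc1OCc1ccccc1 | intermediate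
11 | racemic trans-3,5,7-tris(benzyloxy)-2-[3,4-bis(benzyloxy)phenyl]chroman-4-one (2S,3S enantiomer shown) | O=C1c2c(OCc3ccccc3)cc(OCc3ccccc3)cc2O[C@@H](c2ccc(OCc3ccccc3)c(OCc3ccccc3)c2)[C@@H]1OCc1ccccc1 | intermediate
12 | (2S,3S,4S)-3,5,7-tris(benzyloxy)-2-[3,4-bis(benzyloxy)phenyl]chroman-4-ol (all-cis) | O[C@H]1c2c(OCc3ccccc3)cc(OCc3ccccc3)cc2O[C@@H](c2ccc(OCc3ccccc3)c(OCc3ccccc3)c2)[C@H]1OCc1ccccc1 | intermediate
13 | (−)-epicatechin, (2R,3R)-2-(3,4-dihydroxyphenyl)chromane-3,5,7-triol | Oc1cc(O)c2c(c1)O[C@H](c1ccc(O)c(O)c1)[C@H](O)C2 | starting material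
14 | (2R,3R)-5,7-bis(benzyloxy)-2-[3,4-bis(benzyloxy)phenyl]chroman-3-ol | O(Cc3ccccc3)c1cc(OCc3ccccc3)c2c(c1)O[C@H](c1ccc(OCc3ccccc3)c(OCc3ccccc3)c1)[C@H](O)C2 | intermediate
15 | (2R,3R,4S)-5,7-bis(benzyloxy)-2-[3,4-bis(benzyloxy)phenyl]-4-(2-ethoxyethoxy)chroman-3-ol | O(Cc3ccccc3)c1cc(OCc3ccccc3)c2c(c1)O[C@H](c1ccc(OCc3ccccc3)c(OCc3ccccc3)c1)[C@H](O)[C@H]2OCCOCC | intermediate
16 | (2R,3R,4S)-3,5,7-tris(benzyloxy)-2-[3,4-bis(benzyloxy)phenyl]-4-(2-ethoxyethoxy)chromane | O(Cc3ccccc3)c1cc(OCc3ccccc3)c2c(c1)O[C@H](c1ccc(OCc3ccccc3)c(OCc3ccccc3)c1)[C@H](OCc3ccccc3)[C@H]2OCCOCC | intermediate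
17 | (2R,3S,4S)-3,5,7-tris(benzyloxy)-2-[3,4-bis(benzyloxy)phenyl]-4-[(2,6-dimethylphenyl)sulfanyl]chromane | O(Cc3ccccc3)c1cc(OCc3ccccc3)c2c(c1)O[C@H](c1ccc(OCc3ccccc3)c(OCc3ccccc3)c1)[C@H](OCc3ccccc3)[C@H]2Sc1c(C)cccc1C | intermediate
18 | deca-O-benzyl epicatechin-(4β→8)-epicatechin bearing a 4β-[(2,6-dimethylphenyl)sulfanyl] group on the lower unit (upper unit 2R,3R,4R; lower unit 2R,3S,4S) | O(Cc3ccccc3)c1cc(OCc3ccccc3)c2c(c1)O[C@H](c1ccc(OCc3ccccc3)c(OCc3ccccc3)c1)[C@H](OCc3ccccc3)[C@H]2c1c(OCc3ccccc3)cc(OCc3ccccc3)c2c1O[C@H](c1ccc(OCc3ccccc3)c(OCc3ccccc3)c1)[C@H](OCc3ccccc3)[C@H]2Sc1c(C)cccc1C | intermediate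
19 | pentadeca-O-benzyl ether of 20 (top unit 2R,3R,4R; middle unit 2R,3R,4S; bottom unit 2S,3S,4S) | O(Cc3ccccc3)c1cc(OCc3ccccc3)c2c(c1)O[C@H](c1ccc(OCc3ccccc3)c(OCc3ccccc3)c1)[C@H](OCc3ccccc3)[C@H]2c1c(OCc3ccccc3)cc(OCc3ccccc3)c2c1O[C@H](c1ccc(OCc3ccccc3)c(OCc3ccccc3)c1)[C@H](OCc3ccccc3)[C@H]2O[C@H]1c2c(OCc3ccccc3)cc(OCc3ccccc3)cc2O[C@@H](c2ccc(OCc3ccccc3)c(OCc3ccccc3)c2)[C@H]1OCc1ccccc1 | intermediate
20 | CNP0310719.1: epicatechin-(4β→8)-epicatechin whose C4 (4S) is joined through an ether oxygen to C4 of an all-cis (2S,3S,4S)-flavan-3,4-diol unit | Oc1cc(O)c2c(c1)O[C@H](c1ccc(O)c(O)c1)[C@H](O)[C@H]2c1c(O)cc(O)c2c1O[C@H](c1ccc(O)c(O)c1)[C@H](O)[C@H]2O[C@H]1c2c(O)cc(O)cc2O[C@@H](c2ccc(O)c(O)c2)[C@H]1O | target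

**Step count and risks**

Total step count: 12. Longest linear sequence: 7 steps (steps 1 to 5, 11 and 12, or steps 6 to 12).

Steps most likely to fail:

Step 4 (Proposed new method). The ring closure by fluoride displacement may be slower than the loss of the aldolate by retro-aldol followed by intermolecular arylation of the enolate, or than dehydration of the aldol to a chalcone that can no longer cyclise. The fallback uses known chemistry, sets out from 7 and comes back to the route at 11. The fluoride of 7 is exchanged for hydroxide by SNAr (KOH, DMSO/H2O, 80 °C) to give the phenol 2-(benzyloxy)-1-[2,4-bis(benzyloxy)-6-hydroxyphenyl]ethan-1-one F1. Claisen–Schmidt condensation of this phenol with 8 (KOH, EtOH, 25 °C) gives the chalcone (Z)-2-(benzyloxy)-1-[2,4-bis(benzyloxy)-6-hydroxyphenyl]-3-[3,4-bis(benzyloxy)phenyl]prop-2-en-1-one F2. Its oxa-Michael ring closure (NaOAc, EtOH, reflux) should give the racemic trans ketone 11.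

Step 11. Capture of the C4 cation by the hindered secondary hydroxyl of 12 may lose out to C-alkylation of the electron-rich A rings of either partner or to hydrolysis by traces of water, or the arylthio group may be activated too slowly by silver. The fallback sets out from 18 and 12 and comes back at 19. The thioether 18 is converted by silver-assisted acetolysis (AgOAc, AcOH/CH2Cl2, 25 °C) into the 4β-acetate of the deca-O-benzyl dimer F3, and 12 is silylated (Me3SiCl, imidazole, CH2Cl2) to (2S,3R,4S)-3,5,7-tris(benzyloxy)-2-[3,4-bis(benzyloxy)phenyl]-4-(trimethylsilyloxy)chromane F4. The acetate and the silyl ether are then joined with catalytic TMSOTf (CH2Cl2, 4 Å MS, −78 °C) in an acid-free silyl-transfer etherification to give 19.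

Step 5. Epimerisation at C3 may be slower than reduction, so that the 2S ketone is reduced as its trans epimer; the catalyst may discriminate poorly between the two C2 antipodes; or the acid-labile 4-hydroxyflavan may ionise in the formate medium. The fallback sets out from 11 and comes back at 12. The lithium enolate of 11 (LiN(i-Pr)2, THF, −78 °C) is protonated kinetically anti to the 2-aryl group (2,6-di-tert-butylphenol, −78 °C) to give racemic cis-3,5,7-tris(benzyloxy)-2-[3,4-bis(benzyloxy)phenyl]chroman-4-one F5. Reduction anti to both cis substituents (LiBH(s-Bu)3, THF, −78 °C) gives racemic all-cis 3,5,7-tris(benzyloxy)-2-[3,4-bis(benzyloxy)phenyl]chroman-4-ol F6. Esterification with (S)-2-methoxy-2-phenylacetic acid (DCC, DMAP, CH2Cl2) and chromatographic separation of the two diastereomers gives the (S)-2-methoxy-2-phenylacetate of the (2S,3S,4S) alcohol F7, whose saponification (LiOH, THF/H2O) gives 12.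

Further compounds

F1 | step 4 | 2-(benzyloxy)-1-[2,4-bis(benzyloxy)-6-hydroxyphenyl]ethan-1-one | O=C(COCc1ccccc1)c1c(O)cc(OCc2ccccc2)cc1OCc1ccccc1
F2 | step 4 | (Z)-2-(benzyloxy)-1-[2,4-bis(benzyloxy)-6-hydroxyphenyl]-3-[3,4-bis(benzyloxy)phenyl]prop-2-en-1-one | O=C(c1c(O)cc(OCc2ccccc2)cc1OCc1ccccc1)/C(OCc1ccccc1)=C/c1ccc(OCc2ccccc2)c(OCc2ccccc2)c1
F3 | step 11 | 4β-acetate of the deca-O-benzyl dimer (upper unit 2R,3R,4R; lower unit 2R,3S,4S) | O(Cc3ccccc3)c1cc(OCc3ccccc3)c2c(c1)O[C@H](c1ccc(OCc3ccccc3)c(OCc3ccccc3)c1)[C@H](OCc3ccccc3)[C@H]2c1c(OCc3ccccc3)cc(OCc3ccccc3)c2c1O[C@H](c1ccc(OCc3ccccc3)c(OCc3ccccc3)c1)[C@H](OCc3ccccc3)[C@H]2OC(C)=O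
F4 | step 11 | (2S,3R,4S)-3,5,7-tris(benzyloxy)-2-[3,4-bis(benzyloxy)phenyl]-4-(trimethylsilyloxy)chromane | C[Si](C)(C)O[C@H]1c2c(OCc3ccccc3)cc(OCc3ccccc3)cc2O[C@@H](c2ccc(OCc3ccccc3)c(OCc3ccccc3)c2)[C@H]1OCc1ccccc1
F5 | step 5 | racemic cis-3,5,7-tris(benzyloxy)-2-[3,4-bis(benzyloxy)phenyl]chroman-4-one (2S,3R enantiomer shown) | O=C1c2c(OCc3ccccc3)cc(OCc3ccccc3)cc2O[C@@H](c2ccc(OCc3ccccc3)c(OCc3ccccc3)c2)[C@H]1OCc1ccccc1
F6 | step 5 | racemic all-cis 3,5,7-tris(benzyloxy)-2-[3,4-bis(benzyloxy)phenyl]chroman-4-ol (2S,3S,4S enantiomer shown) | O[C@H]1c2c(OCc3ccccc3)cc(OCc3ccccc3)cc2O[C@@H](c2ccc(OCc3ccccc3)c(OCc3ccccc3)c2)[C@H]1OCc1ccccc1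
F7 | step 5 | (2S,3R,4S)-3,5,7-tris(benzyloxy)-2-[3,4-bis(benzyloxy)phenyl]chroman-4-yl (S)-2-methoxy-2-phenylacetate | CO[C@H](C(=O)O[C@H]1c2c(OCc3ccccc3)cc(OCc3ccccc3)cc2O[C@@H](c2ccc(OCc3ccccc3)c(OCc3ccccc3)c2)[C@H]1OCc1ccccc1)c1ccccc1
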